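## Retrosynthetic overview

1. Target ⇐ acetal hydrolysis, alcohol oxidation, hydroboration of a 1,1-disubstituted side-chain alkene (sets the side-chain stereocentre), acetylation and Stille hydroxymethylation ⇐ enol triflate of a 2,3-disubstituted cyclopentanone.
2. Enol triflate ⇐ 2-(diethoxymethyl)cyclopent-2-en-1-one + alkenyl Grignard reagent from (E)-geranylacetone (Shapiro reaction): a copper-catalysed asymmetric conjugate addition sets the ring stereocentre C3, and O-triflation of the enolate fixes the C1=C2 double bond.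
3. Enone ⇐ 3,3-diethoxyprop-1-yne + ethylene + CO by a Pauson–Khand reaction: the C1–C5 and C3–C4 bonds (and C1–C2) form in one operation from three components.
4. Enabling feature: in the cyclopentene (C1 carries CH2OAc, C2 the formyl group, C3 the side chain) the unsubstituted C4H2–C5H2 pair is an ethylene unit. It sits between C3, the β-carbon of a latent enone, and C1, a latent ketone carbon (ketone ⇒ enol triflate ⇒ C–CH2OAc). C2–C3 is a terminal alkyne carrying the masked formyl group, so the ring is a cyclopent-2-enone retron.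
5. Ring order: the cyclopentene is the only ring and is made first (step 1); every other carbon is attached to it afterwards.

Key step: step 1

Remark: the enantiomer of the chiral ligand in step 4 is chosen to deliver the alkenyl group to the face that gives R-configured C3.
Remark: isomerically pure (E)-geranylacetone, 3,3-diethoxyprop-1-yne, the sulfonohydrazide of step 2 and (tributylstannyl)methanol are taken as commercial.

## Route

Step 1
Reactants: 1 3,3-diethoxyprop-1-yne; 2 ethylene; 3 carbon monoxide
Product: 4 2-(diethoxymethyl)cyclopent-2-en-1-one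
Conditions: Co2(CO)8 (5 mol%), tetramethylthiourea (30 mol%), ethylene (30 bar), CO (5 bar), toluene, 80 °C, autoclave
Reagents that add atoms: none
Why: Pauson–Khand [2+2+1] cycloaddition: the alkyne binds the dicobalt carbonyl as a bridging alkyne complex, ethylene inserts into the cobalt–carbon bond of the unsubstituted alkyne terminus (C3–C4), CO inserts into the new cobalt–alkyl bond (C5–C1), and reductive elimination joins the acyl carbon to the acetal-bearing alkyne carbon (C1–C2) and frees the catalyst. The closest known reaction type is the catalytic intermolecular Pauson–Khand reaction of terminal alkynes with ethylene under CO pressure, which gives 2-substituted cyclopent-2-enones. The one ring closes by reductive elimination from a cobaltacycle, a metal-templated annulation and not a polar ring closure. No stereocentre is formed. The step needs regioselectivity (acetal carbon next to the carbonyl) and chemoselectivity (cross-reaction over alkyne oligomerisation); the first is secured because ethylene inserts at the sterically free terminal CH of the alkyne, the second by the large excess and pressure of ethylene over a dilute alkyne.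

Step 2
Reactants: 5 (E)-geranylacetone; 6 2,4,6-tri(propan-2-yl)benzenesulfonohydrazide
Product: 7 N'-[(5E)-6,10-dimethylundeca-5,9-dien-2-ylidene]-2,4,6-tri(propan-2-yl)benzenesulfonohydrazide
Conditions: MeOH, cat. HCl, rt
Reagents that add atoms: none
Why: Acid-catalysed condensation of the methyl ketone with the arylsulfonyl hydrazide gives the sulfonylhydrazone needed for the Shapiro reaction; no stereocentre is involved.

Step 3
Reactants: 7
Product: 9 (5E)-2-iodo-6,10-dimethylundeca-1,5,9-triene, via alkenyllithium 8 (not isolated)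
Conditions: n-BuLi (2.2 equiv), TMEDA, hexane, –78 → 0 °C; then I2, THF, –78 °C
Reagents that add atoms: iodine, II
Why: Shapiro reaction: the second deprotonation occurs kinetically at the methyl group, loss of sulfinate and N2 gives the less substituted 2-lithio-1-alkene, and iodine traps it as the 1,1-disubstituted vinyl iodide without touching the (E)-trisubstituted alkene.

Step 4
Reactants: 9 (5E)-2-iodo-6,10-dimethylundeca-1,5,9-triene; 4 2-(diethoxymethyl)cyclopent-2-en-1-one
Product: 12 (3R)-2-(diethoxymethyl)-3-[(5E)-6,10-dimethylundeca-1,5,9-trien-2-yl]cyclopent-1-en-1-yl trifluoromethanesulfonate, via alkenylmagnesium iodide 10 (not isolated), via magnesium enolate 11 (not isolated)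
Conditions: Mg, Et2O, rt; then CuBr·SMe2 (5 mol%), 1-[2-(diphenylphosphino)ferrocenyl]ethyldicyclohexylphosphine (Josiphos, 6 mol%, antipode giving 12), slow addition to 4, t-BuOMe, –78 °C; then N-(5-chloropyridin-2-yl)bis(trifluoromethanesulfonimide), –78 → –20 °C
Reagents that add atoms: N-(5-chloropyridin-2-yl)bis(trifluoromethanesulfonimide), O=S(=O)(N(c1ccc(Cl)cn1)S(=O)(=O)C(F)(F)F)C(F)(F)F
Why: Copper-catalysed asymmetric conjugate addition of a Grignard reagent to an α-substituted cyclic enone with O-sulfonylation of the regiodefined magnesium enolate: the chiral copper–diphosphine complex delivers the alkenyl group to one face of C3 (catalyst control, R), and cold trapping fixes the C1=C2 enolate before it can equilibrate or lose ethoxide.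

Step 5
Reactants: 12 the enol triflate; 13 (tributylstannyl)methanol
Product: 14 [(3R)-2-(diethoxymethyl)-3-[(5E)-6,10-dimethylundeca-1,5,9-trien-2-yl]cyclopent-1-en-1-yl]methanol
Conditions: Pd(PPh3)4 (5 mol%), LiCl (3 equiv), 1,4-dioxane, 95 °C
Reagents that add atoms: none
Why: Stille coupling of the enol triflate with the hydroxymethylstannane (chloride assists transmetalation) puts the CH2OH carbon on C1 with the C1=C2 double bond already in place.

Step 6
Reactants: 14
Product: 15 [(3R)-2-(diethoxymethyl)-3-[(5E)-6,10-dimethylundeca-1,5,9-trien-2-yl]cyclopent-1-en-1-yl]methyl acetate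
Conditions: Ac2O, pyridine, DMAP (cat.), CH2Cl2, 0 °C → rt
Reagents that add atoms: acetic anhydride, CC(=O)OC(C)=O
Why: DMAP-catalysed O-acetylation of the only hydroxyl group, a primary allylic alcohol.

Step 7
Reactants: 15
Product: 17 [(3R)-2-(diethoxymethyl)-3-[(2S,5E)-1-hydroxy-6,10-dimethylundeca-5,9-dien-2-yl]cyclopent-1-en-1-yl]methyl acetate, via alkylborane 16 (not isolated)
Conditions: 9-BBN (1.2 equiv), THF, 0 °C → rt; then NaBO3·4H2O, H2O, rt
Reagents that add atoms: sodium perborate, [Na+].[Na+].O[B-]1(O)OO[B-](O)(O)OO1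
Why: Hydroboration–oxidation: the hindered borane adds only to the 1,1-disubstituted alkene (boron on the CH2 terminus) and should approach the face opposite the acetal-bearing C2 in the conformer whose C3–H bond eclipses the alkene (1,2-induction), setting the new stereocentre as S; perborate oxidation retains configuration and spares the acetate.

Step 8
Reactants: 17
Product: 18 [(3R)-2-(diethoxymethyl)-3-[(2S,5E)-6,10-dimethyl-1-oxoundeca-5,9-dien-2-yl]cyclopent-1-en-1-yl]methyl acetate
Conditions: Dess–Martin periodinane, NaHCO3, CH2Cl2, 0 °C → rt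
Reagents that add atoms: none
Why: Dess–Martin oxidation of the primary alcohol to the aldehyde under buffered, non-basic conditions that should not epimerise the new α-stereocentre.

Step 9
Reactants: 18
Product: 19 [(3R)-2-formyl-3-[(2S,5E)-6,10-dimethyl-1-oxoundeca-5,9-dien-2-yl]cyclopent-1-en-1-yl]methyl acetate
Conditions: AcOH/THF/H2O (3:1:1), rt
Reagents that add atoms: water, O
Why: Acid-catalysed acetal hydrolysis: the allylic diethyl acetal ionises easily to an allyl-stabilised oxocarbenium ion, so the enal is unmasked under conditions mild enough to keep the acetate, the α-stereocentre and the polyene.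

## Compound list

1 | 3,3-diethoxyprop-1-yne | C#CC(OCC)OCC | starting material
2 | ethylene | C=C | starting material
3 | carbon monoxide | [C-]#[O+] | starting material
4 | 2-(diethoxymethyl)cyclopent-2-en-1-one | O=C1CCC=C1C(OCC)OCC | intermediate
5 | (E)-geranylacetone, (5E)-6,10-dimethylundeca-5,9-dien-2-one | CC(=O)CC/C=C(\C)CCC=C(C)C | starting material
6 | 2,4,6-tri(propan-2-yl)benzenesulfonohydrazide | CC(C)c1cc(C(C)C)c(S(=O)(=O)NN)c(C(C)C)c1 | starting material
7 | N'-[(5E)-6,10-dimethylundeca-5,9-dien-2-ylidene]-2,4,6-tri(propan-2-yl)benzenesulfonohydrazide | CC(CC/C=C(\C)CCC=C(C)C)=NNS(=O)(=O)c1c(C(C)C)cc(C(C)C)cc1C(C)C | intermediate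
8 | [(5E)-6,10-dimethylundeca-1,5,9-trien-2-yl]lithium | [Li]C(=C)CC/C=C(\C)CCC=C(C)C | intermediate
9 | (5E)-2-iodo-6,10-dimethylundeca-1,5,9-triene | IC(=C)CC/C=C(\C)CCC=C(C)C | intermediate
10 | [(5E)-6,10-dimethylundeca-1,5,9-trien-2-yl]magnesium iodide | I[Mg]C(=C)CC/C=C(\C)CCC=C(C)C | intermediate
11 | iodomagnesium (3R)-2-(diethoxymethyl)-3-[(5E)-6,10-dimethylundeca-1,5,9-trien-2-yl]cyclopent-1-en-1-olate | I[Mg]OC1=C(C(OCC)OCC)[C@@H](C(=C)CC/C=C(\C)CCC=C(C)C)CC1 | intermediate
12 | (3R)-2-(diethoxymethyl)-3-[(5E)-6,10-dimethylundeca-1,5,9-trien-2-yl]cyclopent-1-en-1-yl trifluoromethanesulfonate | FC(F)(F)S(=O)(=O)OC1=C(C(OCC)OCC)[C@@H](C(=C)CC/C=C(\C)CCC=C(C)C)CC1 | intermediate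
13 | (tributylstannyl)methanol | OC[Sn](CCCC)(CCCC)CCCC | starting material
14 | [(3R)-2-(diethoxymethyl)-3-[(5E)-6,10-dimethylundeca-1,5,9-trien-2-yl]cyclopent-1-en-1-yl]methanol | OCC1=C(C(OCC)OCC)[C@@H](C(=C)CC/C=C(\C)CCC=C(C)C)CC1 | intermediate
15 | [(3R)-2-(diethoxymethyl)-3-[(5E)-6,10-dimethylundeca-1,5,9-trien-2-yl]cyclopent-1-en-1-yl]methyl acetate | CC(=O)OCC1=C(C(OCC)OCC)[C@@H](C(=C)CC/C=C(\C)CCC=C(C)C)CC1 | intermediate
16 | [(3R)-3-[(2S,5E)-1-(9-borabicyclo[3.3.1]nonan-9-yl)-6,10-dimethylundeca-5,9-dien-2-yl]-2-(diethoxymethyl)cyclopent-1-en-1-yl]methyl acetate | CC(=O)OCC1=C(C(OCC)OCC)[C@@H]([C@@H](CB2C3CCCC2CCC3)CC/C=C(\C)CCC=C(C)C)CC1 | intermediate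
17 | [(3R)-2-(diethoxymethyl)-3-[(2S,5E)-1-hydroxy-6,10-dimethylundeca-5,9-dien-2-yl]cyclopent-1-en-1-yl]methyl acetate | CC(=O)OCC1=C(C(OCC)OCC)[C@@H]([C@@H](CO)CC/C=C(\C)CCC=C(C)C)CC1 | intermediate
18 | [(3R)-2-(diethoxymethyl)-3-[(2S,5E)-6,10-dimethyl-1-oxoundeca-5,9-dien-2-yl]cyclopent-1-en-1-yl]methyl acetate | CC(=O)OCC1=C(C(OCC)OCC)[C@@H]([C@@H](C=O)CC/C=C(\C)CCC=C(C)C)CC1 | intermediate
19 | [(3R)-2-formyl-3-[(2S,5E)-6,10-dimethyl-1-oxoundeca-5,9-dien-2-yl]cyclopent-1-en-1-yl]methyl acetate | CC(=O)OCC1=C(C=O)[C@@H]([C@@H](C=O)CC/C=C(\C)CCC=C(C)C)CC1 | target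

## Step count and risks

Total step count: 9. Longest linear sequence: 8 steps (steps 2–9, from geranylacetone); the ring branch is steps 1 and 4–9.

Steps most likely to fail:

Step 4. The uncatalysed background addition of the alkenyl Grignard reagent may erode the facial discrimination of the copper catalyst, and the magnesium enolate may lose ethoxide before it is sulfonylated. The fallback sets out from 9 and 4 and comes back at 12. Miyaura borylation of 9 (B2pin2, Pd(dppf)Cl2, KOPh, toluene, 50 °C) gives 2-[(5E)-6,10-dimethylundeca-1,5,9-trien-2-yl]-4,4,5,5-tetramethyl-1,3,2-dioxaborolane F1. Hayashi–Miyaura addition of F1 to 4 ([Rh(cod)OH]2, BINAP enantiomer as required, dioxane/H2O, 60 °C) gives, after protonation of the enolate in the flask, (3S)-2-(diethoxymethyl)-3-[(5E)-6,10-dimethylundeca-1,5,9-trien-2-yl]cyclopentan-1-one F2 (same spatial arrangement at C3; the descriptor changes because C2 is now sp3). Formation of the thermodynamic, more substituted C1=C2 enolate (KHMDS, 0.95 equiv, THF, –78 → 0 °C) and PhNTf2 then return 12.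

Step 7. Borane delivery to the 1,1-disubstituted alkene may discriminate poorly between its two faces, since the controlling stereocentre carries two ring carbons of similar size. The fallback sets out from the hydroboration product of 15 and comes back at 17. The epimeric alcohols are separated by chromatography. The unwanted [(3R)-2-(diethoxymethyl)-3-[(2R,5E)-1-hydroxy-6,10-dimethylundeca-5,9-dien-2-yl]cyclopent-1-en-1-yl]methyl acetate F3 is oxidised (Dess–Martin periodinane) to the epimeric aldehyde [(3R)-2-(diethoxymethyl)-3-[(2R,5E)-6,10-dimethyl-1-oxoundeca-5,9-dien-2-yl]cyclopent-1-en-1-yl]methyl acetate F4. Catalytic DBU equilibrates its α-stereocentre through the enol, and NaBH4 (MeOH, 0 °C) reduces the mixture back to the separable alcohols, so that 17 is harvested and F3 recycled.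

Step 1. Ethylene uptake by the cobalt–alkyne complex may be slow under ethylene–CO pressure, so that alkyne oligomerisation or thermal loss of the acetal competes. The fallback does not use 1–3; it sets out from commercial cyclopent-2-en-1-one F5 and comes back at 4. Morita–Baylis–Hillman hydroxymethylation (aqueous CH2O, imidazole, THF/H2O, rt) gives 2-(hydroxymethyl)cyclopent-2-en-1-one F6. Oxidation with MnO2 (CH2Cl2) gives the reactive 5-oxocyclopent-1-ene-1-carbaldehyde F7, which is trapped in the same flask as its diethyl acetal (HC(OEt)3, EtOH, PPTS) to give 4.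

Further compounds
F1 | step 4 | 2-[(5E)-6,10-dimethylundeca-1,5,9-trien-2-yl]-4,4,5,5-tetramethyl-1,3,2-dioxaborolane | C=C(B1OC(C)(C)C(C)(C)O1)CC/C=C(\C)CCC=C(C)C
F2 | step 4 | (3S)-2-(diethoxymethyl)-3-[(5E)-6,10-dimethylundeca-1,5,9-trien-2-yl]cyclopentan-1-one | O=C1C(C(OCC)OCC)[C@@H](C(=C)CC/C=C(\C)CCC=C(C)C)CC1
F3 | step 7 | [(3R)-2-(diethoxymethyl)-3-[(2R,5E)-1-hydroxy-6,10-dimethylundeca-5,9-dien-2-yl]cyclopent-1-en-1-yl]methyl acetate | CC(=O)OCC1=C(C(OCC)OCC)[C@@H]([C@H](CO)CC/C=C(\C)CCC=C(C)C)CC1
F4 | step 7 | [(3R)-2-(diethoxymethyl)-3-[(2R,5E)-6,10-dimethyl-1-oxoundeca-5,9-dien-2-yl]cyclopent-1-en-1-yl]methyl acetate | CC(=O)OCC1=C(C(OCC)OCC)[C@@H]([C@H](C=O)CC/C=C(\C)CCC=C(C)C)CC1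
F5 | step 1 | cyclopent-2-en-1-one | O=C1CCC=C1
F6 | step 1 | 2-(hydroxymethyl)cyclopent-2-en-1-one | O=C1CCC=C1CO
F7 | step 1 | 5-oxocyclopent-1-ene-1-carbaldehyde | O=CC1=CCCC1=O
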